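**Plan**

- The target is acyclic apart from the benzene ring of the 4‑hydroxybenzoate, which is bought in. Numbering the dodecatrienyl chain from the ether CH2 as C1, the (4E,6E,8E)‑triene has a central C6=C7 ethene unit flanked by two sp2–sp2 single bonds, C5–C6 and C7–C8.
- Retrosynthesis: the primary and phenolic hydroxyls are first masked as silyl ethers. C5–C6 and C7–C8 are then cut together, giving a C6=C7 stannyl–boryl ethene, (E)‑1‑iodopent‑1‑ene (C8–C12) and a glyceryl (E)‑5‑iodopent‑4‑enyl ether (C1–C5).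
- The glyceryl piece is cut at the ester C–O bond (a 4‑silyloxybenzoic acid) and at the O–C1 ether bond (pent‑4‑ynyl tosylate plus (R)‑solketal).
- Forward: the O–C1 ether is made first, then the C4=C5 vinyl iodide, acetonide removal, primary silylation and esterification. One pot then joins C7–C8 (tin) and C5–C6 (boron), and a final desilylation gives the target. No ring is formed.
- Stereochemistry: the glycerol C2 centre comes from (R)‑solketal and no bond to it is ever broken. The three E alkenes come from syn‑hydrozirconation of two terminal alkynes and from the E‑configured linchpin, all transferred with retention.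

Key step: step 10

Remark on the chemistry: the phenol is carried as a triisopropylsilyl ether because an aryl tert‑butyldimethylsilyl ether para to the carboxyl group would be at risk under the aqueous base of the boron stage; the descriptor at glycerol C2 reads R in the silylated compounds and S in the target only because CIP priorities change, not the spatial arrangement.

**Route**

Step 1
Reactants: 1 pent‑4‑yn‑1‑ol
Product: 2 pent‑4‑yn‑1‑yl 4‑methylbenzenesulfonate
Conditions: TsCl (1.2 equiv), Et3N, DMAP (cat.), CH2Cl2, 0 °C to rt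
Reagents that add atoms: p‑toluenesulfonyl chloride, Cc1ccc(cc1)S(Cl)(=O)=O
Why: Tosylation of an unhindered primary alcohol under amine base with DMAP catalysis is routine and does not touch the terminal alkyne.

Step 2
Reactants: 3 (R)‑solketal, [(4R)‑2,2‑dimethyl‑1,3‑dioxolan‑4‑yl]methanol; 2 pent‑4‑yn‑1‑yl 4‑methylbenzenesulfonate
Product: 4 (4R)‑2,2‑dimethyl‑4‑[(pent‑4‑yn‑1‑yloxy)methyl]‑1,3‑dioxolane
Conditions: NaH (1.1 equiv), THF/DMF, 0 °C; then 2 (1.15 equiv), Bu4NI (cat.), 0 °C to rt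
Reagents that add atoms: none
Why: Williamson ether synthesis, in which the sodium alkoxide of 3 displaces the primary tosylate by SN2; the acetonide is base‑stable and the stereocentre is not involved, so its configuration is carried over.

Step 3
Reactants: 4 (4R)‑2,2‑dimethyl‑4‑[(pent‑4‑yn‑1‑yloxy)methyl]‑1,3‑dioxolane
Product: 6 (4R)‑4‑({[(4E)‑5‑iodopent‑4‑en‑1‑yl]oxy}methyl)‑2,2‑dimethyl‑1,3‑dioxolane, via alkenylzirconocene chloride 5 (not isolated)
Conditions: Cp2Zr(H)Cl (1.3 equiv), THF, rt, dark; then I2, 0 °C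
Reagents that add atoms: iodine, II
Why: Hydrozirconation–iodination, in which syn addition of Zr–H places zirconium on the terminal carbon and iodinolysis of the C–Zr bond proceeds with retention to give the E‑vinyl iodide; ether and acetonide are inert to Cp2Zr(H)Cl.

Step 4
Reactants: 6 (4R)‑4‑({[(4E)‑5‑iodopent‑4‑en‑1‑yl]oxy}methyl)‑2,2‑dimethyl‑1,3‑dioxolane
Product: 7 (2S)‑3‑{[(4E)‑5‑iodopent‑4‑en‑1‑yl]oxy}propane‑1,2‑diol
Conditions: 1 M aq HCl/THF (1:4), rt
Reagents that add atoms: none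
Why: Acid‑catalysed acetal hydrolysis should free the 1,2‑diol while the vinyl iodide and the ether survive dilute acid and no C–O bond at the stereocentre is broken.

Step 5
Reactants: 7 (2S)‑3‑{[(4E)‑5‑iodopent‑4‑en‑1‑yl]oxy}propane‑1,2‑diol
Product: 8 (2R)‑1‑[(tert‑butyldimethylsilyl)oxy]‑3‑{[(4E)‑5‑iodopent‑4‑en‑1‑yl]oxy}propan‑2‑ol
Conditions: TBSCl (1.05 equiv), imidazole, CH2Cl2, −20 to 0 °C
Reagents that add atoms: tert‑butyldimethylsilyl chloride, CC(C)(C)[Si](C)(C)Cl
Why: Selective silylation, since the bulky silyl chloride should react with the primary hydroxyl much faster than with the flanked secondary one at low temperature.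

Step 6
Reactants: 9 4‑hydroxybenzoic acid
Product: 11 4‑[(triisopropylsilyl)oxy]benzoic acid, via triisopropylsilyl 4‑[(triisopropylsilyl)oxy]benzoate 10 (not isolated)
Conditions: TIPSCl (2.2 equiv), imidazole, DMF, rt; then K2CO3, THF/H2O, rt; then 1 M HCl to pH 3
Reagents that add atoms: triisopropylsilyl chloride, CC(C)[Si](Cl)(C(C)C)C(C)C
Why: Double silylation followed by selective hydrolysis of the silyl ester, which is far more labile to mild carbonate than the hindered aryl silyl ether, is the standard way to mask only the phenol of a hydroxybenzoic acid.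

Step 7
Reactants: 8 (2R)‑1‑[(tert‑butyldimethylsilyl)oxy]‑3‑{[(4E)‑5‑iodopent‑4‑en‑1‑yl]oxy}propan‑2‑ol; 11 4‑[(triisopropylsilyl)oxy]benzoic acid
Product: 12 (2R)‑1‑[(tert‑butyldimethylsilyl)oxy]‑3‑{[(4E)‑5‑iodopent‑4‑en‑1‑yl]oxy}propan‑2‑yl 4‑[(triisopropylsilyl)oxy]benzoate
Conditions: 11 (1.3 equiv), DCC (1.4 equiv), DMAP (0.2 equiv), CH2Cl2, 0 °C to rt
Reagents that add atoms: none
Why: Steglich esterification through the O‑acylisourea and the acylpyridinium ion acylates the secondary alcohol at oxygen, so the C–O bond at the stereocentre stays intact and the configuration is retained; silyl ethers and the vinyl iodide are inert.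

Step 8
Reactants: 13 pent‑1‑yne
Product: 15 (E)‑1‑iodopent‑1‑ene, via (E)‑pent‑1‑enylzirconocene chloride 14 (not isolated)
Conditions: Cp2Zr(H)Cl (1.1 equiv), CH2Cl2, rt, dark; then I2, 0 °C; careful concentration (volatile)
Reagents that add atoms: iodine, II
Why: Hydrozirconation–iodination of a terminal alkyne, with syn addition and stereoretentive iodinolysis, should give the E‑vinyl iodide.

Step 9
Reactants: 16 (E)‑1,2‑bis(tributylstannyl)ethene
Product: 18 tributyl[(E)‑2‑(4,4,5,5‑tetramethyl‑1,3,2‑dioxaborolan‑2‑yl)ethenyl]stannane, via (E)‑2‑(tributylstannyl)ethenyllithium 17 (not isolated)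
Conditions: n‑BuLi (1.0 equiv), THF, −78 °C; then iPrOBpin (1.2 equiv), −78 °C to rt; H2O quench
Reagents that add atoms: 2‑isopropoxy‑4,4,5,5‑tetramethyl‑1,3,2‑dioxaborolane, CC(C)OB1OC(C)(C)C(C)(C)O1
Why: Tin–lithium exchange with one equivalent of n‑BuLi gives the E‑vinyllithium with retention of geometry, and borylation of a vinyllithium with iPrOBpin through the ate complex is a standard route to pinacol boronates.

Step 10
Reactants: 15 (E)‑1‑iodopent‑1‑ene; 18 tributyl[(E)‑2‑(4,4,5,5‑tetramethyl‑1,3,2‑dioxaborolan‑2‑yl)ethenyl]stannane; 12 (2R)‑1‑[(tert‑butyldimethylsilyl)oxy]‑3‑{[(4E)‑5‑iodopent‑4‑en‑1‑yl]oxy}propan‑2‑yl 4‑[(triisopropylsilyl)oxy]benzoate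
Product: 20 (2R)‑1‑[(tert‑butyldimethylsilyl)oxy]‑3‑{[(4E,6E,8E)‑dodeca‑4,6,8‑trien‑1‑yl]oxy}propan‑2‑yl 4‑[(triisopropylsilyl)oxy]benzoate, via (1E,3E)‑hepta‑1,3‑dienyl pinacol boronate 19 (not isolated)
Conditions: 15 (1.2 equiv), 18 (1.25 equiv), PdCl2(MeCN)2 (5 mol %), degassed DMF, rt, dark; then 12 (1.0 equiv), Pd(PPh3)4 (5 mol %), 3 M aq K3PO4 (4 equiv), THF, rt to 40 °C
Reagents that add atoms: none
Why: In the first stage zerovalent palladium, formed in situ from the divalent precatalyst PdCl2(MeCN)2, inserts into the C8–I bond of 15, the vinyl group of 18 is transferred from tin to palladium, and reductive elimination forms C7–C8 to leave dienyl boronate 19, whose tricoordinate boron cannot transmetalate in neutral DMF. Adding 12, fresh Pd(PPh3)4 and aqueous K3PO4 then activates boron, the dienyl group is transferred to the alkenylpalladium iodide derived from 12, and reductive elimination forms C5–C6. The closest known reaction type is the one‑pot Stille then Suzuki–Miyaura polyene assembly with 1‑stannyl‑2‑boryl alkenes. No ring is closed and no stereocentre is created, the glycerol centre being a spectator. The all‑E triene follows because oxidative addition, both transmetalations and reductive elimination retain geometry at sp2 carbon, so the three E alkenes of the partners are carried through. The required tin‑before‑boron chemoselectivity is secured by withholding base until 15 is consumed, and the secondary benzoate, the hindered aryl TIPS ether and the primary TBS ether should tolerate phosphate base near room temperature.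

Step 11
Reactants: 20 (2R)‑1‑[(tert‑butyldimethylsilyl)oxy]‑3‑{[(4E,6E,8E)‑dodeca‑4,6,8‑trien‑1‑yl]oxy}propan‑2‑yl 4‑[(triisopropylsilyl)oxy]benzoate
Product: 21 (2S)‑1‑{[(4E,6E,8E)‑dodeca‑4,6,8‑trien‑1‑yl]oxy}‑3‑hydroxypropan‑2‑yl 4‑hydroxybenzoate
Conditions: Bu4NF (3 equiv), AcOH (3.3 equiv), THF, 0 °C to rt, dark, argon
Reagents that add atoms: none
Why: Fluoride‑mediated desilylation should cleave both the aryl and the primary silyl ether, and the acetic acid buffer protonates the primary alkoxide as it forms, which should suppress base‑catalysed migration of the benzoate from O2 to O3; ester and triene are inert.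

**Compound list**

1 | pent‑4‑yn‑1‑ol | C#CCCCO | starting material
2 | pent‑4‑yn‑1‑yl 4‑methylbenzenesulfonate | C#CCCCOS(=O)(=O)c1ccc(C)cc1 | intermediate
3 | (R)‑solketal, [(4R)‑2,2‑dimethyl‑1,3‑dioxolan‑4‑yl]methanol | OC[C@@H]1COC(C)(C)O1 | starting material
4 | (4R)‑2,2‑dimethyl‑4‑[(pent‑4‑yn‑1‑yloxy)methyl]‑1,3‑dioxolane | C#CCCCOC[C@@H]1COC(C)(C)O1 | intermediate
5 | chlorobis(cyclopentadienyl)[(1E)‑5‑{[(4R)‑2,2‑dimethyl‑1,3‑dioxolan‑4‑yl]methoxy}pent‑1‑en‑1‑yl]zirconium (cyclopentadienyl rings drawn as sigma‑bonded) | Cl[Zr](/C=C/CCCOC[C@@H]1COC(C)(C)O1)(C1C=CC=C1)C1C=CC=C1 | intermediate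
6 | (4R)‑4‑({[(4E)‑5‑iodopent‑4‑en‑1‑yl]oxy}methyl)‑2,2‑dimethyl‑1,3‑dioxolane | I/C=C/CCCOC[C@@H]1COC(C)(C)O1 | intermediate
7 | (2S)‑3‑{[(4E)‑5‑iodopent‑4‑en‑1‑yl]oxy}propane‑1,2‑diol | I/C=C/CCCOC[C@@H](O)CO | intermediate
8 | (2R)‑1‑[(tert‑butyldimethylsilyl)oxy]‑3‑{[(4E)‑5‑iodopent‑4‑en‑1‑yl]oxy}propan‑2‑ol | I/C=C/CCCOC[C@@H](O)CO[Si](C)(C)C(C)(C)C | intermediate
9 | 4‑hydroxybenzoic acid | OC(=O)c1ccc(O)cc1 | starting material
10 | triisopropylsilyl 4‑[(triisopropylsilyl)oxy]benzoate | CC(C)[Si](C(C)C)(C(C)C)OC(=O)c1ccc(O[Si](C(C)C)(C(C)C)C(C)C)cc1 | intermediate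
11 | 4‑[(triisopropylsilyl)oxy]benzoic acid | OC(=O)c1ccc(O[Si](C(C)C)(C(C)C)C(C)C)cc1 | intermediate
12 | (2R)‑1‑[(tert‑butyldimethylsilyl)oxy]‑3‑{[(4E)‑5‑iodopent‑4‑en‑1‑yl]oxy}propan‑2‑yl 4‑[(triisopropylsilyl)oxy]benzoate | I/C=C/CCCOC[C@H](CO[Si](C)(C)C(C)(C)C)OC(=O)c1ccc(O[Si](C(C)C)(C(C)C)C(C)C)cc1 | intermediate
13 | pent‑1‑yne | CCCC#C | starting material
14 | chlorobis(cyclopentadienyl)[(E)‑pent‑1‑en‑1‑yl]zirconium (cyclopentadienyl rings drawn as sigma‑bonded) | CCC/C=C/[Zr](Cl)(C1C=CC=C1)C1C=CC=C1 | intermediate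
15 | (E)‑1‑iodopent‑1‑ene | CCC/C=C/I | intermediate
16 | (E)‑1,2‑bis(tributylstannyl)ethene | CCCC[Sn](CCCC)(CCCC)/C=C/[Sn](CCCC)(CCCC)CCCC | starting material
17 | (E)‑2‑(tributylstannyl)ethenyllithium | [Li]/C=C/[Sn](CCCC)(CCCC)CCCC | intermediate
18 | tributyl[(E)‑2‑(4,4,5,5‑tetramethyl‑1,3,2‑dioxaborolan‑2‑yl)ethenyl]stannane | CCCC[Sn](CCCC)(CCCC)/C=C/B1OC(C)(C)C(C)(C)O1 | intermediate
19 | 2‑[(1E,3E)‑hepta‑1,3‑dien‑1‑yl]‑4,4,5,5‑tetramethyl‑1,3,2‑dioxaborolane | CCC/C=C/C=C/B1OC(C)(C)C(C)(C)O1 | intermediate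
20 | (2R)‑1‑[(tert‑butyldimethylsilyl)oxy]‑3‑{[(4E,6E,8E)‑dodeca‑4,6,8‑trien‑1‑yl]oxy}propan‑2‑yl 4‑[(triisopropylsilyl)oxy]benzoate | CCC/C=C/C=C/C=C/CCCOC[C@H](CO[Si](C)(C)C(C)(C)C)OC(=O)c1ccc(O[Si](C(C)C)(C(C)C)C(C)C)cc1 | intermediate
21 | (2S)‑1‑{[(4E,6E,8E)‑dodeca‑4,6,8‑trien‑1‑yl]oxy}‑3‑hydroxypropan‑2‑yl 4‑hydroxybenzoate (CNP0352133.1) | CCC/C=C/C=C/C=C/CCCOC[C@H](CO)OC(=O)c1ccc(O)cc1 | target

**Step count and risks**

Total step count: 11. Longest linear sequence: 8 steps (steps 1, 2, 3, 4, 5, 7, 10 and 11).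

Steps most likely to fail:

1. Step 10. The aqueous base of the boron stage may strip the aryl silyl ether or begin to cleave the benzoate, the dienyl boronate may protodeboronate, or unreacted iodopentene may be carried into the second stage and scramble the partners. The fallback is a base‑free double Stille sequence that sets out from 15 and 16. Excess 16 (3 equiv) is coupled once with 15 (PdCl2(MeCN)2, DMF, rt) to give tributyl[(1E,3E)‑hepta‑1,3‑dien‑1‑yl]stannane F1, purified on Et3N‑deactivated silica with recovery of surplus 16. F1 is then coupled with 12 under neutral conditions (Pd2(dba)3, AsPh3, DMF, rt), which comes back to the route at 20.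

2. Step 11. The 4‑hydroxybenzoyl group may migrate from the secondary to the newly freed primary oxygen during desilylation, and long exposure may isomerise or oxidise the triene. The fallback replaces the primary silyl ether by an acid‑labile trityl‑type ether and sets out from 7.
   - Primary‑selective tritylation (DMTrCl, pyridine, 0 °C) gives (2R)‑1‑[bis(4‑methoxyphenyl)(phenyl)methoxy]‑3‑{[(4E)‑5‑iodopent‑4‑en‑1‑yl]oxy}propan‑2‑ol F2.
   - Steglich esterification with 11 gives the corresponding 4‑[(triisopropylsilyl)oxy]benzoate F3.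
   - The same one‑pot tin‑then‑boron coupling with 15 and 18 gives the trityl‑protected triene F4.
   - Buffered fluoride (Bu4NF, AcOH, THF, 0 °C) removes only the aryl silyl group, at a stage where no free aliphatic hydroxyl exists to accept the acyl group, and gives the phenol F5.
   - Brief detritylation under mild acid (80% aq AcOH, 0 °C to rt), where acyl migration is slow, comes back to the route at 21.

3. Step 9. Tin–lithium exchange may stop short or run on to double exchange, and the product may suffer protodestannylation or prove hard to separate from tetrabutylstannane. The fallback avoids tin and sets out from 15. A Heck–Mizoroki reaction of 15 with vinylboronic acid pinacol ester (Pd(OAc)2, P(o‑tol)3, AgOAc, MeCN, 50 °C) should give the (1E,3E)‑dienyl boronate directly, so the sequence comes back to the route at 19, now isolated. A separate Suzuki–Miyaura coupling of 19 with 12 (Pd(PPh3)4, aq K3PO4, THF) then leads on to 20.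

**Further compounds**

F1 | step 10 | tributyl[(1E,3E)‑hepta‑1,3‑dien‑1‑yl]stannane | CCC/C=C/C=C/[Sn](CCCC)(CCCC)CCCC
F2 | step 11 | (2R)‑1‑[bis(4‑methoxyphenyl)(phenyl)methoxy]‑3‑{[(4E)‑5‑iodopent‑4‑en‑1‑yl]oxy}propan‑2‑ol | I/C=C/CCCOC[C@@H](O)COC(c1ccccc1)(c1ccc(OC)cc1)c1ccc(OC)cc1
F3 | step 11 | (2R)‑1‑[bis(4‑methoxyphenyl)(phenyl)methoxy]‑3‑{[(4E)‑5‑iodopent‑4‑en‑1‑yl]oxy}propan‑2‑yl 4‑[(triisopropylsilyl)oxy]benzoate | I/C=C/CCCOC[C@H](COC(c1ccccc1)(c1ccc(OC)cc1)c1ccc(OC)cc1)OC(=O)c1ccc(O[Si](C(C)C)(C(C)C)C(C)C)cc1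
F4 | step 11 | (2R)‑1‑[bis(4‑methoxyphenyl)(phenyl)methoxy]‑3‑{[(4E,6E,8E)‑dodeca‑4,6,8‑trien‑1‑yl]oxy}propan‑2‑yl 4‑[(triisopropylsilyl)oxy]benzoate | CCC/C=C/C=C/C=C/CCCOC[C@H](COC(c1ccccc1)(c1ccc(OC)cc1)c1ccc(OC)cc1)OC(=O)c1ccc(O[Si](C(C)C)(C(C)C)C(C)C)cc1
F5 | step 11 | (2R)‑1‑[bis(4‑methoxyphenyl)(phenyl)methoxy]‑3‑{[(4E,6E,8E)‑dodeca‑4,6,8‑trien‑1‑yl]oxy}propan‑2‑yl 4‑hydroxybenzoate | CCC/C=C/C=C/C=C/CCCOC[C@H](COC(c1ccccc1)(c1ccc(OC)cc1)c1ccc(OC)cc1)OC(=O)c1ccc(O)cc1
F0 | step 9 | none | none
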